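**Plan**

- Retrosynthesis: the 7‑OH and 3'‑OH are masked as TIPS ethers and the 2'‑ and 5'‑O‑methyl groups are taken off. The 2'‑oxygen is then re‑joined to C4, so the isoflavan becomes a cis‑pterocarpan. That pterocarpan is cut at C3–C1' and at C4–O(2') into a 2H‑chromene (rings A and C) and a 1,4‑benzoquinone (ring B).
- Enabling feature: on ring B the 2'‑oxygen is ortho to C1' and can bridge to C4 of ring C as a dihydrobenzofuran. O2' and O5' are para to each other, so they are the two carbonyls of a quinone. The 4'‑OMe serves as the chelating group for titanium and the 3'‑oxygen is carried as a non‑chelating silyl ether.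
- Forward order: 2‑methoxyresorcinol is monosilylated. One portion is propargylated and rearranged to the chromene (ring C closed); the other is oxidised to the quinone. The [3+2] union closes the temporary furan ring. O‑methylation, hydrogenolysis of the benzylic C4–O bond (furan opened), a second O‑methylation and desilylation follow.
- Stereochemistry: the single stereocentre C3 (S) is C6a of the pterocarpan and is set in the [3+2] step by the chiral TADDOLate on titanium. C11a follows from the cis ring fusion and is erased by hydrogenolysis. No later step breaks a bond at C3.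

Key step: step 5

Assumption: the (R,R)‑TADDOL‑derived titanium complex is taken to deliver the (6aS,11aS) series; if the sense proves opposite, the (S,S)‑ligand is used with no other change.

Numbering: pterocarpan numbering (O5, C6, C6a, C11a, O11) is used for the tetracycles and isoflavan numbering for the ring‑opened compounds. The quinone is numbered C1(=O), C2(OMe), C3(OSi), C4(=O), C5–H, C6–H.

**Route**

Step 1
Reactants: 1 2‑methoxyresorcinol; 2 triisopropylsilyl chloride
Product: 3 2‑methoxy‑3‑(triisopropylsilyloxy)phenol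
Conditions: TIPSCl (0.9 equiv), imidazole, DMF, 0 °C
Reagents that add atoms: triisopropylsilyl chloride (2), CC(C)[Si](Cl)(C(C)C)C(C)C
Why: Imidazole‑promoted O‑silylation of one of two equivalent phenols, run with the silyl chloride as the limiting reagent so that the mono‑ether dominates and unreacted 1 and any bis‑ether are removed by chromatography.

Step 2
Reactants: 3 2‑methoxy‑3‑(triisopropylsilyloxy)phenol; 4 propargyl bromide
Product: 5 triisopropyl[2‑methoxy‑3‑(prop‑2‑yn‑1‑yloxy)phenoxy]silane
Conditions: K2CO3, acetone, 56 °C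
Reagents that add atoms: propargyl bromide (4), C#CCBr
Why: Williamson etherification of the one free phenol with a reactive propargylic bromide under K2CO3 in acetone, conditions that an aryl TIPS ether meta to the phenoxide tolerates.

Step 3
Reactants: 5 triisopropyl[2‑methoxy‑3‑(prop‑2‑yn‑1‑yloxy)phenoxy]silane
Product: 8 8‑methoxy‑7‑(triisopropylsilyloxy)‑2H‑chromene, via allenylphenol 6 (not isolated), via ortho‑quinone methide 7 (not isolated)
Conditions: PhNEt2, 200 °C, sealed tube
Reagents that add atoms: none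
Why: Aryl propargyl ether Claisen rearrangement onto the only unsubstituted ortho carbon, enolisation to 6, [1,5]‑hydrogen shift to 7 and oxa‑6π electrocyclisation give the 2H‑chromene in one thermal cascade that involves no acid, base or fluoride able to harm the silyl ether.

Step 4
Reactants: 3 2‑methoxy‑3‑(triisopropylsilyloxy)phenol
Product: 9 2‑methoxy‑3‑(triisopropylsilyloxy)‑1,4‑benzoquinone
Conditions: (KSO3)2NO (2.2 equiv), KH2PO4, H2O–acetone, 0 °C, short contact; extract into CH2Cl2, dry, use at once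
Reagents that add atoms: potassium nitrosodisulfonate (Fremy's salt), [K+].[K+].[O]N(S(=O)(=O)[O-])S(=O)(=O)[O-]
Why: Teuber oxidation of a phenol with a free para position by Fremy's salt, which places the second carbonyl oxygen on the carbon para to the hydroxyl (next to the siloxy group) while the cold, phosphate‑buffered medium and short contact time spare the hydrolytically sensitive vinylogous silyl ester.

Step 5
Reactants: 8 8‑methoxy‑7‑(triisopropylsilyloxy)‑2H‑chromene; 9 2‑methoxy‑3‑(triisopropylsilyloxy)‑1,4‑benzoquinone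
Product: 11 (6aS,11aS)‑8‑hydroxy‑4,9‑dimethoxy‑3,10‑bis(triisopropylsilyloxy)pterocarpan, via zwitterionic adduct 10 (not isolated)
Conditions: TiCl4, Ti(OiPr)4, (R,R)‑TADDOL (forms TiCl2(TADDOLate), 1.5 equiv), CH2Cl2, −78 to −40 °C; then aq. NaHCO3
Reagents that add atoms: none
Why: TiCl2(TADDOLate) chelates the C1 carbonyl and the neighbouring 2‑methoxy oxygen of 9, which makes C5 the electrophilic carbon; the styrene‑type C3 of 8 adds there in a conjugate sense to give the titanium dienolate/benzylic cation 10, whose C4 cation is stabilised by O1 and the para 7‑siloxy group. The C4 carbonyl oxygen of the quinone, made nucleophilic by the 2‑methoxy donor, then captures the cation in a 5‑exo‑trig closure of the dihydrobenzofuran ring, and proton loss aromatises ring B to the 8‑phenol, so that the future C3–C1' bond and the temporary C4–O bond are both formed. The closest known reaction type is the formal [3+2] cycloaddition of 2H‑chromenes and styrenes with 2‑alkoxy‑1,4‑benzoquinones promoted by TADDOLates of tetravalent titanium, which gives cis‑pterocarpans. C6a is set by the face of the chromene double bond that the TADDOLate‑bound quinone can reach, and C11a follows from C6a because the tethered oxygen can only close a cis‑fused six/five ring junction. The step needs regioselection on the quinone (C5, not C6), secured by five‑membered chelation to the small, basic methoxy oxygen in preference to the bulky, weakly basic triisopropylsiloxy oxygen, and attack through chromene C3 rather than C4, secured by the cation‑stabilising O1/7‑O pair.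

Step 6
Reactants: 11 (6aS,11aS)‑8‑hydroxy‑4,9‑dimethoxy‑3,10‑bis(triisopropylsilyloxy)pterocarpan
Product: 12 (6aS,11aS)‑4,8,9‑trimethoxy‑3,10‑bis(triisopropylsilyloxy)pterocarpan
Conditions: MeI, K2CO3, acetone, 40 °C
Reagents that add atoms: iodomethane, CI
Why: Williamson O‑methylation of the only free phenol, which has no silyl ether as an ortho neighbour, so no silyl shift can occur, and which leaves C6a and C11a untouched.

Step 7
Reactants: 12 (6aS,11aS)‑4,8,9‑trimethoxy‑3,10‑bis(triisopropylsilyloxy)pterocarpan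
Product: 13 (3S)‑2'‑hydroxy‑8,4',5'‑trimethoxy‑7,3'‑bis(triisopropylsilyloxy)isoflavan
Conditions: H2 (1 atm), 10% Pd/C, EtOAc–AcOH, rt
Reagents that add atoms: none
Why: Catalytic hydrogenolysis of the benzylic C11a–O11 bond, the classical pterocarpan to 2'‑hydroxyisoflavan conversion, removes the C11a stereocentre and leaves C6a (now C3, S) intact because no bond to it is broken, while aryl silyl and methyl ethers are inert to Pd/C and hydrogen.

Step 8
Reactants: 13 (3S)‑2'‑hydroxy‑8,4',5'‑trimethoxy‑7,3'‑bis(triisopropylsilyloxy)isoflavan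
Product: 14 (3S)‑8,2',4',5'‑tetramethoxy‑7,3'‑bis(triisopropylsilyloxy)isoflavan
Conditions: MeOH, PPh3, DIAD, THF, 0 °C to rt
Reagents that add atoms: methanol, CO
Why: Mitsunobu etherification with methanol methylates the hindered 2'‑phenol under neutral conditions in which the phenoxide exists only as a short‑lived ion pair, which should suppress 1,4 O‑to‑O silyl migration from the neighbouring 3'‑siloxy group.

Step 9
Reactants: 14 (3S)‑8,2',4',5'‑tetramethoxy‑7,3'‑bis(triisopropylsilyloxy)isoflavan
Product: 15 (3S)‑7,3'‑dihydroxy‑8,2',4',5'‑tetramethoxyisoflavan (CNP0201239.1)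
Conditions: TBAF, AcOH, THF, 0 °C
Reagents that add atoms: none
Why: Fluoride‑induced cleavage of both aryl TIPS ethers, buffered with acetic acid so that the electron‑rich phenols are released protonated and are not exposed to base and air, with the non‑acidic C3 stereocentre unaffected.

**Compound list**

1 | 2‑methoxyresorcinol (2‑methoxybenzene‑1,3‑diol) | COc1c(O)cccc1O | starting material
2 | triisopropylsilyl chloride | CC(C)[Si](Cl)(C(C)C)C(C)C | starting material
3 | 2‑methoxy‑3‑(triisopropylsilyloxy)phenol | COc1c(O)cccc1O[Si](C(C)C)(C(C)C)C(C)C | intermediate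
4 | propargyl bromide | C#CCBr | starting material
5 | triisopropyl[2‑methoxy‑3‑(prop‑2‑yn‑1‑yloxy)phenoxy]silane | COc1c(OCC#C)cccc1O[Si](C(C)C)(C(C)C)C(C)C | intermediate
6 | 2‑methoxy‑6‑(propa‑1,2‑dien‑1‑yl)‑3‑(triisopropylsilyloxy)phenol (allenylphenol, not isolated) | COc1c(O)c(C=C=C)ccc1O[Si](C(C)C)(C(C)C)C(C)C | intermediate
7 | 2‑methoxy‑6‑(prop‑2‑en‑1‑ylidene)‑3‑(triisopropylsilyloxy)cyclohexa‑2,4‑dien‑1‑one (ortho‑quinone methide, not isolated) | C=CC=C1C=CC(O[Si](C(C)C)(C(C)C)C(C)C)=C(OC)C1=O | intermediate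
8 | 8‑methoxy‑7‑(triisopropylsilyloxy)‑2H‑chromene | COc1c(O[Si](C(C)C)(C(C)C)C(C)C)ccc2C=CCOc12 | intermediate
9 | 2‑methoxy‑3‑(triisopropylsilyloxy)‑1,4‑benzoquinone | COC1=C(O[Si](C(C)C)(C(C)C)C(C)C)C(=O)C=CC1=O | intermediate
10 | zwitterionic C3–C5 adduct: dienolate of the quinone unit joined at its C5 to C3 of a chroman‑4‑yl cation, drawn without titanium; chroman C3 as in the target, the quinone‑derived CH centre is transient and left undefined (not isolated) | [O-]C1=CC(C(=O)C(O[Si](C(C)C)(C(C)C)C(C)C)=C1OC)[C@H]1COc2c(OC)c(O[Si](C(C)C)(C(C)C)C(C)C)ccc2[CH+]1 | intermediate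
11 | (6aS,11aS)‑8‑hydroxy‑4,9‑dimethoxy‑3,10‑bis(triisopropylsilyloxy)pterocarpan (cis‑fused) | COc1c(O)cc2c(c1O[Si](C(C)C)(C(C)C)C(C)C)O[C@@H]1c3ccc(O[Si](C(C)C)(C(C)C)C(C)C)c(OC)c3OC[C@H]21 | intermediate
12 | (6aS,11aS)‑4,8,9‑trimethoxy‑3,10‑bis(triisopropylsilyloxy)pterocarpan | COc1c(OC)cc2c(c1O[Si](C(C)C)(C(C)C)C(C)C)O[C@@H]1c3ccc(O[Si](C(C)C)(C(C)C)C(C)C)c(OC)c3OC[C@H]21 | intermediate
13 | (3S)‑2'‑hydroxy‑8,4',5'‑trimethoxy‑7,3'‑bis(triisopropylsilyloxy)isoflavan | COc1cc([C@H]2COc3c(ccc(O[Si](C(C)C)(C(C)C)C(C)C)c3OC)C2)c(O)c(O[Si](C(C)C)(C(C)C)C(C)C)c1OC | intermediate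
14 | (3S)‑8,2',4',5'‑tetramethoxy‑7,3'‑bis(triisopropylsilyloxy)isoflavan | COc1cc([C@H]2COc3c(ccc(O[Si](C(C)C)(C(C)C)C(C)C)c3OC)C2)c(OC)c(O[Si](C(C)C)(C(C)C)C(C)C)c1OC | intermediate
15 | (3S)‑7,3'‑dihydroxy‑8,2',4',5'‑tetramethoxyisoflavan (CNP0201239.1) | COc1cc([C@H]2COc3c(ccc(O)c3OC)C2)c(OC)c(O)c1OC | target

**Count**

Total steps: 9. Longest linear sequence: 8 steps (steps 1, 2, 3, 5, 6, 7, 8, 9; 1 → 3 → 5 → 8 → 11 → 12 → 13 → 14 → 15).

**Steps most likely to fail**

Step 5. Titanium may engage the siloxy‑flanked carbonyl, or its chloride may strip the silyl group from the vinylogous silyl ester. Either would send the C–C bond to C6 or destroy the quinone. Enantiofacial discrimination may also erode on this more hindered pair.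

The fallback sets out from chromene 8 and purchased 2‑methoxy‑1,4‑benzoquinone, the quinone class for which this titanium‑promoted [3+2] reaction is established and which has only one alkoxy group, so no regiochemical choice arises. The same TADDOLate conditions should give (6aS,11aS)‑8‑hydroxy‑4,9‑dimethoxy‑3‑(triisopropylsilyloxy)pterocarpan F1. MeI/K2CO3 in acetone converts it into (6aS,11aS)‑4,8,9‑trimethoxy‑3‑(triisopropylsilyloxy)pterocarpan F2. Directed ortho‑lithiation at C10, the position flanked by the 9‑methoxy group and O11 (n‑BuLi, TMEDA, THF, 0 °C), gives the C10‑lithio pterocarpan F3. It is trapped with B(OMe)3 as the C10 dimethyl boronate F4, which is oxidised in the same flask with H2O2 in pH 7 buffer to (6aS,11aS)‑10‑hydroxy‑4,8,9‑trimethoxy‑3‑(triisopropylsilyloxy)pterocarpan F5. Silylation with TIPSOTf/2,6‑lutidine in CH2Cl2 then returns compound 12.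

Step 4. The silyl group may be lost by hydrolysis of the vinylogous silyl ester in the aqueous oxidant. The oxidation may also be diverted to the free ortho position, because the para carbon is shielded by the neighbouring siloxy group.

The fallback reverses the order of oxidation and silylation and sets out from compound 1. Fremy's salt in phosphate buffer oxidises the unprotected resorcinol to 3‑hydroxy‑2‑methoxy‑1,4‑benzoquinone F6. This is silylated under anhydrous conditions (TIPSOTf, 2,6‑lutidine, CH2Cl2, −78 °C) and so comes back to the route at compound 9.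

Step 8. 1,4 O‑to‑O migration of the 3'‑silyl group onto the freed 2'‑oxygen, or sluggish alkylation of this doubly flanked phenol, would scramble which oxygen is methylated.

The fallback replaces the silyl groups by sulfonates before ring opening and sets out from compound 12. TBAF/AcOH gives (6aS,11aS)‑3,10‑dihydroxy‑4,8,9‑trimethoxypterocarpan F7. TsCl, Et3N and DMAP in CH2Cl2 give (6aS,11aS)‑4,8,9‑trimethoxy‑3,10‑bis(tosyloxy)pterocarpan F8. Hydrogenolysis (H2, Pd/C, EtOAc–AcOH) opens it to (3S)‑2'‑hydroxy‑8,4',5'‑trimethoxy‑7,3'‑bis(tosyloxy)isoflavan F9. MeI/K2CO3 in acetone then gives (3S)‑8,2',4',5'‑tetramethoxy‑7,3'‑bis(tosyloxy)isoflavan F10. Removal of both sulfonates with KOH in degassed MeOH–H2O at reflux comes back to the route at compound 15.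

Further compounds
F1 | step 5 | (6aS,11aS)‑8‑hydroxy‑4,9‑dimethoxy‑3‑(triisopropylsilyloxy)pterocarpan | COc1c(O)cc2c(c1)O[C@@H]1c3ccc(O[Si](C(C)C)(C(C)C)C(C)C)c(OC)c3OC[C@H]21
F2 | step 5 | (6aS,11aS)‑4,8,9‑trimethoxy‑3‑(triisopropylsilyloxy)pterocarpan | COc1c(OC)cc2c(c1)O[C@@H]1c3ccc(O[Si](C(C)C)(C(C)C)C(C)C)c(OC)c3OC[C@H]21
F3 | step 5 | C10‑lithio derivative of F2 | COc1c(OC)cc2c(c1[Li])O[C@@H]1c3ccc(O[Si](C(C)C)(C(C)C)C(C)C)c(OC)c3OC[C@H]21
F4 | step 5 | C10 dimethyl boronate of F2 | COc1c(OC)cc2c(c1B(OC)OC)O[C@@H]1c3ccc(O[Si](C(C)C)(C(C)C)C(C)C)c(OC)c3OC[C@H]21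
F5 | step 5 | (6aS,11aS)‑10‑hydroxy‑4,8,9‑trimethoxy‑3‑(triisopropylsilyloxy)pterocarpan | COc1c(OC)cc2c(c1O)O[C@@H]1c3ccc(O[Si](C(C)C)(C(C)C)C(C)C)c(OC)c3OC[C@H]21
F6 | step 4 | 3‑hydroxy‑2‑methoxy‑1,4‑benzoquinone | COC1=C(O)C(=O)C=CC1=O
F7 | step 8 | (6aS,11aS)‑3,10‑dihydroxy‑4,8,9‑trimethoxypterocarpan | COc1c(OC)cc2c(c1O)O[C@@H]1c3ccc(O)c(OC)c3OC[C@H]21
F8 | step 8 | (6aS,11aS)‑4,8,9‑trimethoxy‑3,10‑bis(tosyloxy)pterocarpan | COc1c(OC)cc2c(c1OS(=O)(=O)c1ccc(C)cc1)O[C@@H]1c3ccc(OS(=O)(=O)c4ccc(C)cc4)c(OC)c3OC[C@H]21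
F9 | step 8 | (3S)‑2'‑hydroxy‑8,4',5'‑trimethoxy‑7,3'‑bis(tosyloxy)isoflavan | COc1cc([C@H]2COc3c(ccc(OS(=O)(=O)c4ccc(C)cc4)c3OC)C2)c(O)c(OS(=O)(=O)c2ccc(C)cc2)c1OC
F10 | step 8 | (3S)‑8,2',4',5'‑tetramethoxy‑7,3'‑bis(tosyloxy)isoflavan | COc1cc([C@H]2COc3c(ccc(OS(=O)(=O)c4ccc(C)cc4)c3OC)C2)c(OC)c(OS(=O)(=O)c2ccc(C)cc2)c1OC
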